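## Retrosynthetic overview

1. Ring numbering: C1 (CHOH), C2=C3, C4, C5 (tertiary carbinol carrying chain carbon C1'), C6. The strategy rests on C5 of the cyclohexene ring, which joins O, C1', C4 and C6 with the C2=C3 double bond two bonds away. Read with C1' as a carboxyl carbon, this is the α-oxy-γ,δ-unsaturated acid that an ester-enolate Claisen shift forming C4–C5 leaves behind.
2. The chain is cut at C1'–C2': copper-catalysed opening of spiro-epoxide 23 by the C15 Grignard reagent 29, made from 5-phenylpent-1-yne and 1,10-dibromodecane with a Lindlar reduction for the Z-alkene.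
3. Epoxide 23 comes from acid 19 (reduction, tosylation, desilylative closure). Acid 19 comes from vinyl δ-lactone 16 by Ireland–Claisen ring contraction, the only ring-forming step (cyclohexene ring, C4–C5 bond, C5 stereocentre).
4. Lactone 16 comes from aldehyde 7 (ethyl glyoxylate, allyl bromide, silylation, ozonolysis) by Brown (Z)-γ-alkoxyallylboration, which sets both carbinol centres, then silylation, MOM cleavage and lactonisation.

Key step: step 8

Remark: the centre α to the carbonyl group (C2 of 4–7 and 13–15, C3 of 16) is carried as a mixture of epimers, because it becomes trigonal in step 8.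

Remark: (+)-Ipc2BOMe (made from (−)-α-pinene) is taken to deliver the allyl unit to the Re face of an unbranched aldehyde, the mirror image of the known Si-face delivery by the reagent from (+)-α-pinene.

## Route

Step 1
Reactants: 1 ethyl glyoxylate; 2 allyl bromide
Product: 4 ethyl 2-hydroxypent-4-enoate (racemic), via allylzinc bromide 3 (not isolated)
Conditions: Zn dust, THF/sat. aq. NH4Cl, 0 °C to rt
Reagents that add atoms: none
Why: Barbier allylation, in which the allylzinc species formed on the metal should add to the aldehyde carbonyl far faster than to the ester; the new centre is racemic, which is harmless because step 8 flattens it.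

Step 2
Reactants: 4 ethyl 2-hydroxypent-4-enoate
Product: 5 ethyl 2-[(tert-butyldimethylsilyl)oxy]pent-4-enoate (racemic)
Conditions: TBSCl, imidazole, DMF, rt
Reagents that add atoms: tert-butyldimethylsilyl chloride, CC(C)(C)[Si](C)(C)Cl
Why: Standard imidazole-promoted silylation of a secondary alcohol, which installs the oxygen substituent that later becomes the tertiary C5–O group.

Step 3
Reactants: 5 ethyl 2-[(tert-butyldimethylsilyl)oxy]pent-4-enoate
Product: 7 ethyl 2-[(tert-butyldimethylsilyl)oxy]-4-oxobutanoate (racemic), via ozonide 6 (not isolated)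
Conditions: O3, CH2Cl2, −78 °C; then PPh3, −78 °C to rt
Reagents that add atoms: ozone, [O-][O+]=O
Why: Ozonolysis of the terminal alkene with reductive work-up should give the aldehyde without touching the ester or the silyl ether; the β-silyloxy aldehyde is used at once and kept away from base to avoid β-elimination.

Step 4
Reactants: 8 allyl alcohol
Product: 9 3-(methoxymethoxy)prop-1-ene
Conditions: MOMCl, i-Pr2NEt, CH2Cl2, 0 °C to rt
Reagents that add atoms: chloromethyl methyl ether, COCCl
Why: O-alkylation of the alcohol by the oxocarbenium ion from chloromethyl methyl ether gives the allyl acetal ether needed for the alkoxyallylborane.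

Step 5
Reactants: 7 ethyl 2-[(tert-butyldimethylsilyl)oxy]-4-oxobutanoate; 9 3-(methoxymethoxy)prop-1-ene
Product: 13 ethyl (2RS,4S,5S)-2-[(tert-butyldimethylsilyl)oxy]-4-hydroxy-5-(methoxymethoxy)hept-6-enoate, via lithiated allyl ether 10 (not isolated), via alkoxyallylborane 11 (not isolated), via borinate adduct 12 (not isolated)
Conditions: 9, s-BuLi, THF, −78 °C; (+)-Ipc2BOMe, −78 °C; BF3·OEt2, then 7, −78 °C; pH 7 phosphate buffer, MeOH, 30% H2O2, 0 °C to rt
Reagents that add atoms: none
Why: Brown asymmetric alkoxyallylboration through a closed chair transition state, in which the Z geometry of the γ-alkoxyallyl unit gives the syn relationship of C4 and C5 and the isopinocampheyl groups direct attack to the Re face of the aldehyde to give (4S,5S); the neutral oxidative work-up is chosen to keep the γ-hydroxy ester from lactonising.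

Step 6
Reactants: 13 ethyl (2RS,4S,5S)-2-[(tert-butyldimethylsilyl)oxy]-4-hydroxy-5-(methoxymethoxy)hept-6-enoate
Product: 14 ethyl (2RS,4S,5S)-2,4-bis[(tert-butyldimethylsilyl)oxy]-5-(methoxymethoxy)hept-6-enoate
Conditions: TBSOTf, 2,6-lutidine, CH2Cl2, −78 to 0 °C
Reagents that add atoms: tert-butyldimethylsilyl trifluoromethanesulfonate, CC(C)(C)[Si](C)(C)OS(=O)(=O)C(F)(F)F
Why: Silyl triflate with a hindered base silylates the secondary alcohol at low temperature, faster than γ-lactonisation, and blocks the oxygen that must not take part in the ring closure of step 7.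

Step 7
Reactants: 14 ethyl (2RS,4S,5S)-2,4-bis[(tert-butyldimethylsilyl)oxy]-5-(methoxymethoxy)hept-6-enoate
Product: 16 (3RS,5S,6S)-3,5-bis[(tert-butyldimethylsilyl)oxy]-6-ethenyloxan-2-one, via hydroxy ester 15 (not isolated)
Conditions: Me2BBr, CH2Cl2, −78 °C; sat. aq. NaHCO3; crude 15, PPTS (cat.), PhMe, 80 °C
Reagents that add atoms: none
Why: Bromodimethylborane cleaves the acetal ether at −78 °C while silyl ethers survive, and the freed allylic δ-hydroxyl then closes the six-membered lactone by acid-catalysed transesterification (6-exo-trig at the ester carbon), placing the 5-silyloxy and 6-vinyl groups cis as dictated by the syn diol.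

Step 8
Reactants: 16 (3RS,5S,6S)-3,5-bis[(tert-butyldimethylsilyl)oxy]-6-ethenyloxan-2-one
Product: 19 (1S,5S)-1,5-bis[(tert-butyldimethylsilyl)oxy]cyclohex-3-ene-1-carboxylic acid, via silyl ketene acetal 17 (not isolated), via trimethylsilyl ester 18 (not isolated)
Conditions: TMSCl, Et3N, THF, −78 °C, then LiN(i-Pr)2 (slow addition), −78 °C to rt; PhMe, 100 °C; 0.5 M aq. HCl/THF, 0 °C
Reagents that add atoms: none
Why: LiN(i-Pr)2 removes the C3 proton of either epimer of 16 in the presence of TMSCl, so the enolate is trapped at once as cyclic silyl ketene acetal 17, and on heating the O1–C6 bond breaks while C3 bonds to the terminal vinyl carbon in a concerted suprafacial [3,3] shift (Ireland–Claisen rearrangement; the closest precedent is the ring contraction of alkenyl lactones through their silyl ketene acetals, α-alkoxy lactones included). The cyclohexene closes as a ring contraction and not by an exo or endo cyclisation: lactone atoms C3–C6 stay in the ring, the O–C(=O) unit is exchanged for the two vinyl carbons, and because the lactone holds four of the six reacting atoms the transition state can only be a boat of bicyclo[2.2.2]octane shape. The one new stereocentre (C1 of 19, C5 of the target) is controlled by the C6 centre of the lactone, since the pseudoaxial vinyl group can reach C3 only on its own ring face, so the 5-silyloxy group cis to the vinyl group ends cis to the new tertiary C–O bond and trans to the carboxyl group. The ring double bond is necessarily cis and falls between the former C6 and the inner vinyl carbon, which is C2=C3 of the target. The step needs clean O-silylation and no loss of the enolate to a ketene; the internal TMSCl quench at −78 °C and the absence of a leaving group at C4 should secure both. Cold dilute acid then cleaves only the silyl ester 18 and leaves the two silyl ethers in place.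

Step 9
Reactants: 19 (1S,5S)-1,5-bis[(tert-butyldimethylsilyl)oxy]cyclohex-3-ene-1-carboxylic acid
Product: 20 [(1S,5S)-1,5-bis[(tert-butyldimethylsilyl)oxy]cyclohex-3-en-1-yl]methanol
Conditions: LiAlH4, THF, 0 °C to rt
Reagents that add atoms: none
Why: Hydride reduction of the carboxylic acid to the primary alcohol turns the carboxyl carbon into the future C1' without touching the alkene, the silyl ethers or either stereocentre.

Step 10
Reactants: 20 [(1S,5S)-1,5-bis[(tert-butyldimethylsilyl)oxy]cyclohex-3-en-1-yl]methanol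
Product: 21 [(1S,5S)-1,5-bis[(tert-butyldimethylsilyl)oxy]cyclohex-3-en-1-yl]methyl 4-methylbenzenesulfonate
Conditions: TsCl, Et3N, DMAP (cat.), CH2Cl2, 0 °C to rt
Reagents that add atoms: 4-methylbenzenesulfonyl chloride, Cc1ccc(cc1)S(=O)(=O)Cl
Why: Sulfonylation of the only free hydroxyl gives a leaving group on C1' that, being neopentyl-like, is inert to intermolecular attack but well placed for the intramolecular displacement of step 11.

Step 11
Reactants: 21 [(1S,5S)-1,5-bis[(tert-butyldimethylsilyl)oxy]cyclohex-3-en-1-yl]methyl 4-methylbenzenesulfonate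
Product: 23 (3S,5S)-1-oxaspiro[2.5]oct-6-en-5-ol, via diol tosylate 22 (not isolated)
Conditions: TBAF, THF, 0 °C to rt
Reagents that add atoms: none
Why: Fluoride removes both silyl groups and the tertiary alkoxide displaces the adjacent tosylate (intramolecular Williamson closure, 3-exo-tet) without touching either stereocentre; the secondary hydroxyl is trans to the CH2OTs group and cannot compete.

Step 12
Reactants: 24 5-phenylpent-1-yne; 25 1,10-dibromodecane
Product: 27 (15-bromopentadec-4-yn-1-yl)benzene, via lithium acetylide 26 (not isolated)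
Conditions: n-BuLi, THF, −78 °C; then 25 (3 equiv), DMPU, −78 °C to rt
Reagents that add atoms: none
Why: SN2 alkylation of the lithium acetylide by a primary bromide, with the dibromide in excess so that monoalkylation should dominate and the surplus can be distilled off.

Step 13
Reactants: 27 (15-bromopentadec-4-yn-1-yl)benzene
Product: 28 [(4Z)-15-bromopentadec-4-en-1-yl]benzene
Conditions: H2 (1 atm), Pd/CaCO3 poisoned with Pb(OAc)2, quinoline, hexane/EtOAc, rt
Reagents that add atoms: none
Why: Lindlar semi-hydrogenation delivers both hydrogens to one face of the alkyne and should stop at the Z-alkene, leaving the primary bromide intact.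

Step 14
Reactants: 28 [(4Z)-15-bromopentadec-4-en-1-yl]benzene; 23 (3S,5S)-1-oxaspiro[2.5]oct-6-en-5-ol
Product: 30 (1S,3S)-1-[(12Z)-16-phenylhexadec-12-en-1-yl]cyclohex-4-ene-1,3-diol, via Grignard reagent 29 (not isolated)
Conditions: 28, Mg turnings, THF, rt to 40 °C; then CuI (10 mol%), 23 (0.4 equiv relative to 29), THF, −30 to 0 °C; sat. aq. NH4Cl
Reagents that add atoms: none
Why: Copper-catalysed Grignard opening of a 2,2-disubstituted epoxide takes place at the unhindered CH2 terminus (SN2), so the C1'–C2' bond forms and the tertiary alcohol is released with both stereocentres untouched; one equivalent of 29 is spent on the free hydroxyl.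

## Compound list

1 | ethyl glyoxylate | CCOC(=O)C=O | starting material
2 | allyl bromide | C=CCBr | starting material
3 | allylzinc bromide | C=CC[Zn]Br | intermediate
4 | ethyl 2-hydroxypent-4-enoate (racemic) | CCOC(=O)C(O)CC=C | intermediate
5 | ethyl 2-[(tert-butyldimethylsilyl)oxy]pent-4-enoate (racemic) | CCOC(=O)C(O[Si](C)(C)C(C)(C)C)CC=C | intermediate
6 | ethyl 2-[(tert-butyldimethylsilyl)oxy]-3-(1,2,4-trioxolan-3-yl)propanoate | CCOC(=O)C(O[Si](C)(C)C(C)(C)C)CC1OCOO1 | intermediate
7 | ethyl 2-[(tert-butyldimethylsilyl)oxy]-4-oxobutanoate (racemic) | CCOC(=O)C(O[Si](C)(C)C(C)(C)C)CC=O | intermediate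
8 | allyl alcohol | C=CCO | starting material
9 | 3-(methoxymethoxy)prop-1-ene | C=CCOCOC | intermediate
10 | [(2Z)-3-(methoxymethoxy)prop-2-en-1-yl]lithium | [Li]C/C=C\OCOC | intermediate
11 | [(2Z)-3-(methoxymethoxy)prop-2-en-1-yl]bis[(1S,2R,3S,5S)-2,6,6-trimethylbicyclo[3.1.1]hept-3-yl]borane | COCO/C=C\CB([C@H]1C[C@H]2C[C@@H]([C@@H]1C)C2(C)C)[C@H]1C[C@H]2C[C@@H]([C@@H]1C)C2(C)C | intermediate
12 | diisopinocampheylborinate of alcohol 13 | CCOC(=O)C(O[Si](C)(C)C(C)(C)C)C[C@H](OB([C@H]1C[C@H]2C[C@@H]([C@@H]1C)C2(C)C)[C@H]1C[C@H]2C[C@@H]([C@@H]1C)C2(C)C)[C@@H](OCOC)C=C | intermediate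
13 | ethyl (2RS,4S,5S)-2-[(tert-butyldimethylsilyl)oxy]-4-hydroxy-5-(methoxymethoxy)hept-6-enoate | CCOC(=O)C(O[Si](C)(C)C(C)(C)C)C[C@H](O)[C@@H](OCOC)C=C | intermediate
14 | ethyl (2RS,4S,5S)-2,4-bis[(tert-butyldimethylsilyl)oxy]-5-(methoxymethoxy)hept-6-enoate | CCOC(=O)C(O[Si](C)(C)C(C)(C)C)C[C@H](O[Si](C)(C)C(C)(C)C)[C@@H](OCOC)C=C | intermediate
15 | ethyl (2RS,4S,5S)-2,4-bis[(tert-butyldimethylsilyl)oxy]-5-hydroxyhept-6-enoate | CCOC(=O)C(O[Si](C)(C)C(C)(C)C)C[C@H](O[Si](C)(C)C(C)(C)C)[C@@H](O)C=C | intermediate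
16 | (3RS,5S,6S)-3,5-bis[(tert-butyldimethylsilyl)oxy]-6-ethenyloxan-2-one | C=C[C@@H]1OC(=O)C(O[Si](C)(C)C(C)(C)C)C[C@@H]1O[Si](C)(C)C(C)(C)C | intermediate
17 | (2S,3S)-3,5-bis[(tert-butyldimethylsilyl)oxy]-2-ethenyl-6-[(trimethylsilyl)oxy]-3,4-dihydro-2H-pyran | C=C[C@@H]1OC(O[Si](C)(C)C)=C(O[Si](C)(C)C(C)(C)C)C[C@@H]1O[Si](C)(C)C(C)(C)C | intermediate
18 | trimethylsilyl (1S,5S)-1,5-bis[(tert-butyldimethylsilyl)oxy]cyclohex-3-ene-1-carboxylate | CC(C)(C)[Si](C)(C)O[C@@H]1C=CC[C@@](O[Si](C)(C)C(C)(C)C)(C(=O)O[Si](C)(C)C)C1 | intermediate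
19 | (1S,5S)-1,5-bis[(tert-butyldimethylsilyl)oxy]cyclohex-3-ene-1-carboxylic acid | CC(C)(C)[Si](C)(C)O[C@@H]1C=CC[C@@](O[Si](C)(C)C(C)(C)C)(C(=O)O)C1 | intermediate
20 | [(1S,5S)-1,5-bis[(tert-butyldimethylsilyl)oxy]cyclohex-3-en-1-yl]methanol | CC(C)(C)[Si](C)(C)O[C@@H]1C=CC[C@@](O[Si](C)(C)C(C)(C)C)(CO)C1 | intermediate
21 | [(1S,5S)-1,5-bis[(tert-butyldimethylsilyl)oxy]cyclohex-3-en-1-yl]methyl 4-methylbenzenesulfonate | CC(C)(C)[Si](C)(C)O[C@@H]1C=CC[C@@](O[Si](C)(C)C(C)(C)C)(COS(=O)(=O)c2ccc(C)cc2)C1 | intermediate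
22 | [(1S,5S)-1,5-dihydroxycyclohex-3-en-1-yl]methyl 4-methylbenzenesulfonate | O[C@@H]1C=CC[C@@](O)(COS(=O)(=O)c2ccc(C)cc2)C1 | intermediate
23 | (3S,5S)-1-oxaspiro[2.5]oct-6-en-5-ol | O[C@@H]1C=CC[C@@]2(CO2)C1 | intermediate
24 | 5-phenylpent-1-yne | C#CCCCc1ccccc1 | starting material
25 | 1,10-dibromodecane | BrCCCCCCCCCCBr | starting material
26 | (5-phenylpent-1-yn-1-yl)lithium | [Li]C#CCCCc1ccccc1 | intermediate
27 | (15-bromopentadec-4-yn-1-yl)benzene | BrCCCCCCCCCCC#CCCCc1ccccc1 | intermediate
28 | [(4Z)-15-bromopentadec-4-en-1-yl]benzene | BrCCCCCCCCCC/C=C\CCCc1ccccc1 | intermediate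
29 | [(11Z)-15-phenylpentadec-11-en-1-yl]magnesium bromide | Br[Mg]CCCCCCCCCC/C=C\CCCc1ccccc1 | intermediate
30 | (1S,3S)-1-[(12Z)-16-phenylhexadec-12-en-1-yl]cyclohex-4-ene-1,3-diol | O[C@@H]1C=CC[C@@](O)(CCCCCCCCCCC/C=C\CCCc2ccccc2)C1 | target

## Step count and risk

Total step count: 14. Longest linear sequence: 11 steps (steps 1, 2, 3, 5, 6, 7, 8, 9, 10, 11, 14, from ethyl glyoxylate).

**Step 8 (key step).** Enolisation of the hindered α-silyloxy lactone may be incomplete, the enolate may collapse to a ketene before it is silylated, or the silyl ketene acetal may hydrolyse before the boat transition state is reached, so that lactone is returned or destroyed. The fallback abandons the sigmatropic step for a chiral-pool route. It sets out from no numbered compound of the route but from commercial (−)-quinic acid F1, and it comes back to the route at compound 20. Acid-catalysed lactonisation (TsOH, PhMe/DMF, reflux) should give quinide F2, whose cis-3,4-diol is converted with 1,1'-thiocarbonyldiimidazole into the cyclic thionocarbonate F3. Corey–Winter olefination (P(OMe)3, 110 °C) should give the unsaturated lactone 1-hydroxy-6-oxabicyclo[3.2.1]oct-3-en-7-one F4, and NaOMe in MeOH opens it to methyl (1S,5R)-1,5-dihydroxycyclohex-3-ene-1-carboxylate F5. The tertiary centre of F5 already has the configuration of C1 in 19, while the allylic carbinol is epimeric. Mitsunobu inversion (4-nitrobenzoic acid, PPh3, DIAD, THF) should give the 4-nitrobenzoate F6, methanolysis (K2CO3, MeOH) the cis-diol ester F7, and TBSOTf/2,6-lutidine the bis-silyl ether F8. Reduction with i-Bu2AlH (CH2Cl2, −78 to 0 °C) gives 20.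

**Step 5.** The γ-hydroxy ester may close to a γ-butyrolactone during the oxidative work-up, or the silyl group may migrate from O2 to O4; either event blocks the later δ-lactonisation. The fallback replaces the ester by a Weinreb amide, which does not lactonise under neutral conditions. It sets out from ester 5 and comes back at lactone 16. Aminolysis of 5 (MeNHOMe·HCl, i-PrMgCl, THF, −20 °C) should give N-methoxy-N-methyl-2-[(tert-butyldimethylsilyl)oxy]pent-4-enamide F9, and ozonolysis as in step 3 the aldehyde F10. Alkoxyallylboration as in step 5 should give the γ-hydroxy amide F11, and TBSOTf/2,6-lutidine the bis-silyl ether F12. Me2BBr at −78 °C frees the δ-hydroxy amide F13, which should lactonise to 16 on warming with PPTS in PhMe with loss of N,O-dimethylhydroxylamine.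

**Step 7.** One of the silyl ethers may be lost or the allylic C–O bond may ionise under the Lewis acid, or the acetal may be cleaved only in part. The fallback uses an oxidatively removable aryl ether in place of the acetal. It sets out from aldehyde 7 and comes back at hydroxy ester 15. 4-Methoxyphenol is allylated with 2 (K2CO3, acetone) to 1-methoxy-4-(prop-2-en-1-yloxy)benzene F14, which is lithiated (s-BuLi, THF, −78 °C) and converted with (+)-Ipc2BOMe and BF3·OEt2 into the (Z)-γ-aryloxyallylborane. Addition to 7 and the work-up of step 5 should give the syn adduct F15, and TBSOTf/2,6-lutidine its silyl ether F16. (NH4)2Ce(NO3)6 in MeCN/H2O with pyridine at 0 °C should remove the aryl group and give 15, which is lactonised as in step 7.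

## Further compounds

F1 | step 8 | (−)-quinic acid | C1[C@H]([C@H]([C@@H](C[C@@]1(C(=O)O)O)O)O)O
F2 | step 8 | quinide (quinic acid 1,5-lactone) | C1[C@@H](O)[C@@H](O)[C@H]2C[C@]1(O)C(=O)O2
F3 | step 8 | quinide 3,4-thionocarbonate | C1[C@H]2OC(=S)O[C@H]2[C@H]3C[C@]1(O)C(=O)O3
F4 | step 8 | 1-hydroxy-6-oxabicyclo[3.2.1]oct-3-en-7-one (3,4-didehydro-3,4-dideoxyquinide) | C1C=C[C@H]2C[C@]1(O)C(=O)O2
F5 | step 8 | methyl (1S,5R)-1,5-dihydroxycyclohex-3-ene-1-carboxylate | O[C@H]1C=CC[C@@](O)(C(=O)OC)C1
F6 | step 8 | methyl (1S,5S)-1-hydroxy-5-[(4-nitrobenzoyl)oxy]cyclohex-3-ene-1-carboxylate | O=C(O[C@@H]1C=CC[C@@](O)(C(=O)OC)C1)c1ccc(cc1)[N+](=O)[O-]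
F7 | step 8 | methyl (1S,5S)-1,5-dihydroxycyclohex-3-ene-1-carboxylate | O[C@@H]1C=CC[C@@](O)(C(=O)OC)C1
F8 | step 8 | methyl (1S,5S)-1,5-bis[(tert-butyldimethylsilyl)oxy]cyclohex-3-ene-1-carboxylate | CC(C)(C)[Si](C)(C)O[C@@H]1C=CC[C@@](O[Si](C)(C)C(C)(C)C)(C(=O)OC)C1
F9 | step 5 | N-methoxy-N-methyl-2-[(tert-butyldimethylsilyl)oxy]pent-4-enamide (racemic) | CON(C)C(=O)C(O[Si](C)(C)C(C)(C)C)CC=C
F10 | step 5 | N-methoxy-N-methyl-2-[(tert-butyldimethylsilyl)oxy]-4-oxobutanamide (racemic) | CON(C)C(=O)C(O[Si](C)(C)C(C)(C)C)CC=O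
F11 | step 5 | (2RS,4S,5S)-2-[(tert-butyldimethylsilyl)oxy]-4-hydroxy-N-methoxy-5-(methoxymethoxy)-N-methylhept-6-enamide | CON(C)C(=O)C(O[Si](C)(C)C(C)(C)C)C[C@H](O)[C@@H](OCOC)C=C
F12 | step 5 | (2RS,4S,5S)-2,4-bis[(tert-butyldimethylsilyl)oxy]-N-methoxy-5-(methoxymethoxy)-N-methylhept-6-enamide | CON(C)C(=O)C(O[Si](C)(C)C(C)(C)C)C[C@H](O[Si](C)(C)C(C)(C)C)[C@@H](OCOC)C=C
F13 | step 5 | (2RS,4S,5S)-2,4-bis[(tert-butyldimethylsilyl)oxy]-5-hydroxy-N-methoxy-N-methylhept-6-enamide | CON(C)C(=O)C(O[Si](C)(C)C(C)(C)C)C[C@H](O[Si](C)(C)C(C)(C)C)[C@@H](O)C=C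
F14 | step 7 | 1-methoxy-4-(prop-2-en-1-yloxy)benzene | COc1ccc(OCC=C)cc1
F15 | step 7 | ethyl (2RS,4S,5S)-2-[(tert-butyldimethylsilyl)oxy]-4-hydroxy-5-(4-methoxyphenoxy)hept-6-enoate | CCOC(=O)C(O[Si](C)(C)C(C)(C)C)C[C@H](O)[C@@H](Oc1ccc(OC)cc1)C=C
F16 | step 7 | ethyl (2RS,4S,5S)-2,4-bis[(tert-butyldimethylsilyl)oxy]-5-(4-methoxyphenoxy)hept-6-enoate | CCOC(=O)C(O[Si](C)(C)C(C)(C)C)C[C@H](O[Si](C)(C)C(C)(C)C)[C@@H](Oc1ccc(OC)cc1)C=C
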